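**Retrosynthetic overview**
1. Target 20 comes from silyl-protected flavanone 19 by desilylation. 19 comes from its 5,6-dihydro form 18 by dehydrogenation of ring A.
2. 18 comes from aldehyde 16 and tris(silyloxy)triene 14. Ring C is made in one operation by a catalytic asymmetric formal hetero-Diels–Alder reaction that forms C2–C3 and O1–C8a and sets C2.
3. Enabling feature: in ring C the array O1–C8a=C4a–C4(=O)–C3H2–C2 is a 2,3-dihydro-4-pyranone (vinylogous ester) whose C8a=C4a bond is shared with ring A, and the oxygens on C8a and C7 are 1,3-related. With ring A at its 5,6-dihydro (dihydroresorcinol) level, C8a becomes a 1,3-dicarbonyl carbon that can exchange its own oxygen for the aldehyde oxygen.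
4. 14 comes from 4-acetyl-2-alkylcyclohexane-1,3-dione 13, 13 from dione 11, and 11 from 1,5-dimethoxycyclohexa-1,4-diene 8 plus (Z)-allylic bromide 7. The Z olefin comes from anti-carbomagnesiation of propargyl alcohol 1.
5. Ring order: ring B and the carbocycle of ring A are bought, ring C is closed in step 9, and ring A is aromatised in step 10.

Key step: step 9

Assumption: flavanone numbering (O1, C2, C3, C4, C4a, C5–C8, C8a) is used for all intermediates; the target is read as the (2S),(Z) isomer (CH2OH cis to the ArCH2 group); Si-face attack with (S)-BINOL/Ti(OiPr)4 is assumed from the behaviour of this catalyst in allylstannane and silyloxydiene additions to aryl aldehydes, and (R)-BINOL would be used if the triene responds in the opposite sense.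

Abbreviations: TBDPS = tert-butyldiphenylsilyl, TBS = tert-butyldimethylsilyl, TMS = trimethylsilyl, TES = triethylsilyl, TIPS = triisopropylsilyl.

**Step 1**
Reactants: 1 propargyl alcohol
Product: 3 (Z)-3-iodo-2-methylprop-2-en-1-ol, via alkenylmagnesium alkoxide 2 (not isolated)
Conditions: MeMgBr (3 equiv), CuI (10 mol %), Et2O/THF, -10 °C to rt; then I2, 0 °C; aqueous quench
Reagents that add atoms: methylmagnesium bromide C[Mg]Br; iodine II
Why: Copper-catalysed anti-carbomagnesiation of the propargylic alkoxide places methyl on C2 and magnesium on C3 cis to the CH2O group in a five-membered chelate, and iodinolysis with retention fixes the Z trisubstituted olefin of the side chain.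

**Step 2**
Reactants: 3 (Z)-3-iodo-2-methylprop-2-en-1-ol
Product: 4 (Z)-3-iodo-2-methylprop-2-enyl TBDPS ether
Conditions: TBDPSCl, imidazole, CH2Cl2, 0 °C to rt
Reagents that add atoms: tert-butyldiphenylsilyl chloride CC(C)(C)[Si](Cl)(c1ccccc1)c1ccccc1
Why: Imidazole-promoted silylation of a primary alcohol, with TBDPS chosen because it must outlast the aqueous HCl of step 5 and the TFA of step 9.

**Step 3**
Reactants: 4 (Z)-3-iodo-2-methylprop-2-enyl TBDPS ether
Product: 6 (Z)-4-(TBDPS-oxy)-3-methylbut-2-en-1-ol, via alkenylmagnesium chloride 5 (not isolated)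
Conditions: i-PrMgCl·LiCl, THF, -20 °C to rt; then (CH2O)n, 0 °C to rt; aqueous quench
Reagents that add atoms: formaldehyde (as paraformaldehyde) C=O
Why: Iodine–magnesium exchange of an alkenyl iodide proceeds with retention of geometry, the magnesium species is far less prone than its lithium analogue to a 1,4 oxygen-to-carbon silyl shift, and Grignard addition to formaldehyde supplies the missing carbon as a primary allylic alcohol.

**Step 4**
Reactants: 6 (Z)-4-(TBDPS-oxy)-3-methylbut-2-en-1-ol
Product: 7 (Z)-4-bromo-2-methylbut-2-enyl TBDPS ether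
Conditions: CBr4, PPh3, CH2Cl2, 0 °C, used at once
Reagents that add atoms: carbon tetrabromide BrC(Br)(Br)Br
Why: The Appel reaction displaces the alkoxyphosphonium ion by SN2 at a primary allylic carbon under neutral conditions, which should keep both the regiochemistry and the Z geometry.

**Step 5**
Reactants: 8 1,5-dimethoxycyclohexa-1,4-diene (commercial, the Birch product of 1,3-dimethoxybenzene); 7 (Z)-4-bromo-2-methylbut-2-enyl TBDPS ether
Product: 11 2-[(Z)-4-(TBDPS-oxy)-3-methylbut-2-enyl]cyclohexane-1,3-dione, via lithiated diene 9 (not isolated), via alkylated bis(enol ether) 10 (not isolated)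
Conditions: t-BuLi, THF, -78 °C; 7, DMPU, -78 °C to 0 °C; then 1 M HCl, THF, rt
Reagents that add atoms: water O
Why: Deprotonation of the doubly allylic CH2 flanked by both methoxy-bearing carbons gives a cyclohexadienyl anion that is alkylated at its central carbon by SN2 on the primary allylic bromide, and enol ether hydrolysis then releases the 2-substituted 1,3-dione without the O-alkylation and dialkylation of direct dione alkylation, so the chain sits unambiguously on the future C8.

**Step 6**
Reactants: 11 2-[(Z)-4-(TBDPS-oxy)-3-methylbut-2-enyl]cyclohexane-1,3-dione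
Product: 13 4-acetyl-2-[(Z)-4-(TBDPS-oxy)-3-methylbut-2-enyl]cyclohexane-1,3-dione (drawn as its bis-enol), via dilithium dienediolate 12 (not isolated)
Conditions: LDA (commercial solution, 2.3 equiv), THF/DMPU, -78 to 0 °C; MeC(O)N(OMe)Me, -78 to 0 °C; 1 M HCl to pH 4, argon
Reagents that add atoms: N-methoxy-N-methylacetamide CC(=O)N(C)OC
Why: This is a gamma-acylation of a 1,3-dicarbonyl dianion, in which the last-formed and most basic carbanion centre (future C4a) attacks the Weinreb amide and the chelated tetrahedral intermediate prevents further reaction until the quench.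

**Step 7**
Reactants: 13 4-acetyl-2-[(Z)-4-(TBDPS-oxy)-3-methylbut-2-enyl]cyclohexane-1,3-dione
Product: 14 2,4-bis(TMS-oxy)-1-[1-(TMS-oxy)vinyl]-3-[(Z)-4-(TBDPS-oxy)-3-methylbut-2-enyl]cyclohexa-1,3-diene
Conditions: TMSOTf (3.3 equiv), Et3N (4 equiv), Et2O, 0 °C to rt, salt layer removed, used crude
Reagents that add atoms: trimethylsilyl triflate C[Si](C)(C)OS(=O)(=O)C(F)(F)F
Why: Soft enolisation and O-silylation with TMSOTf/Et3N is the standard one-step entry to 1,3-bis(silyloxy)dienes from 1,3-diketones, and the acetyl group can only enolise toward its CH3 because C4a is already sp2, so an achiral planar triene results.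

**Step 8**
Reactants: 15 3,4-dihydroxybenzaldehyde
Product: 16 3,4-bis(TBS-oxy)benzaldehyde
Conditions: TBSCl (2.4 equiv), imidazole, DMF, rt
Reagents that add atoms: tert-butyldimethylsilyl chloride CC(C)(C)[Si](C)(C)Cl
Why: Imidazole-promoted phenol silylation masks the catechol with groups that tolerate the titanium catalyst, TFA and DDQ and leave under buffered fluoride.

**Step 9**
Reactants: 14 tris(silyloxy)triene; 16 3,4-bis(TBS-oxy)benzaldehyde
Product: 18 (2S)-2-[3,4-bis(TBS-oxy)phenyl]-7-hydroxy-8-[(Z)-4-(TBDPS-oxy)-3-methylbut-2-enyl]-2,3,5,6-tetrahydro-4H-chromen-4-one, via (S)-aldol silyl ether 17 (not isolated)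
Conditions: (S)-BINOL (20 mol %), Ti(OiPr)4 (20 mol %), 4 Å MS, Et2O, -20 °C; then TFA, CH2Cl2, 0 °C, short contact, aq NaHCO3
Reagents that add atoms: none
Why: The (S)-BINOL/Ti(OiPr)4 complex activates aldehyde 16 and the unsubstituted C3 terminus of triene 14 adds to it in a vinylogous Mukaiyama aldol reaction (C2–C3 bond) with silyl transfer to give 17; TFA then unmasks the C2 oxygen, which adds to the C8a carbonyl carbon of the 1,3-dicarbonyl unit and expels the original C8a oxygen as siloxane (O1–C8a bond), so the aldehyde C=O is spent across C3 and C8a in a stepwise formal hetero-Diels–Alder reaction. The closest known reaction type is the BINOL–titanium-catalysed addition of Danishefsky-type dienes and 1,3-bis(silyloxy)dienes to aldehydes followed by acid closure to 2-substituted 2,3-dihydro-4-pyranones. Ring C closes by 6-exo-trig hemiketalisation at C8a followed by dehydration, driven by formation of the vinylogous ester O1–C8a=C4a–C4=O. The only new stereocentre, C2, is set in the aldol event by the catalyst, which should expose the Si face of the aryl aldehyde and give the S configuration, and the C2–O bond is not broken afterwards because the oxygen that leaves is the one on C8a. Site selectivity among the nucleophilic carbons C3, C4a and C8 is secured by the substrate, since C3 is the only unsubstituted terminus and attack there leaves a cation delocalised over all three silyloxy groups, and only C8a lies within six-membered reach of the C2 oxygen. The C7 silyl ether falls off in the same acid treatment, which leaves ring A as the 7-hydroxy-5,6-dihydro (vinylogous acid) tautomer ready for aromatisation.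

**Step 10**
Reactants: 18 5,6-dihydroflavanone
Product: 19 (2S)-2-[3,4-bis(TBS-oxy)phenyl]-7-hydroxy-8-[(Z)-4-(TBDPS-oxy)-3-methylbut-2-enyl]chroman-4-one
Conditions: DDQ (1.05 equiv), toluene, 0 °C to rt
Reagents that add atoms: none
Why: In this DDQ dehydrogenation of a cyclohexa-1,3-diene, hydride abstraction from C5 gives an arenium ion stabilised by O1 and the C7 oxygen, loss of a C6 proton gives the resorcinol-type ring A, and the neutral to weakly acidic medium should leave C2 and the Z olefin untouched.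

**Step 11**
Reactants: 19 silyl-protected flavanone
Product: 20 (2S)-2-(3,4-dihydroxyphenyl)-7-hydroxy-8-[(Z)-4-hydroxy-3-methylbut-2-enyl]chroman-4-one (target)
Conditions: TBAF (4 equiv), AcOH (5 equiv), degassed THF, 0 °C to rt
Reagents that add atoms: none
Why: Fluoride-induced cleavage of the two aryl TBS ethers and the primary TBDPS ether, buffered with acetic acid so that no phenoxide-driven ring opening to the chalcone (racemisation at C2) and no acid-induced ionisation of the allylic alcohol should occur.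

**Compound list**
1 | propargyl alcohol | C#CCO | starting material
2 | (Z)-alkenylmagnesium alkoxide from anti-carbomagnesiation | C/C(=C/[Mg]Br)CO[Mg]Br | intermediate
3 | (Z)-3-iodo-2-methylprop-2-en-1-ol | C/C(=C/I)CO | intermediate
4 | (Z)-3-iodo-2-methylprop-2-enyl TBDPS ether | C/C(=C/I)CO[Si](c1ccccc1)(c1ccccc1)C(C)(C)C | intermediate
5 | (Z)-alkenylmagnesium chloride | C/C(=C/[Mg]Cl)CO[Si](c1ccccc1)(c1ccccc1)C(C)(C)C | intermediate
6 | (Z)-4-(TBDPS-oxy)-3-methylbut-2-en-1-ol | C/C(=C/CO)CO[Si](c1ccccc1)(c1ccccc1)C(C)(C)C | intermediate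
7 | (Z)-4-bromo-2-methylbut-2-enyl TBDPS ether | C/C(=C/CBr)CO[Si](c1ccccc1)(c1ccccc1)C(C)(C)C | intermediate
8 | 1,5-dimethoxycyclohexa-1,4-diene | COC1=CCC=C(OC)C1 | starting material
9 | 6-lithio-1,5-dimethoxycyclohexa-1,4-diene | COC1=CCC=C(OC)C1[Li] | intermediate
10 | 6-[(Z)-4-(TBDPS-oxy)-3-methylbut-2-enyl]-1,5-dimethoxycyclohexa-1,4-diene | C/C(=C/CC1C(OC)=CCC=C1OC)CO[Si](c1ccccc1)(c1ccccc1)C(C)(C)C | intermediate
11 | 2-[(Z)-4-(TBDPS-oxy)-3-methylbut-2-enyl]cyclohexane-1,3-dione | C/C(=C/CC1C(=O)CCCC1=O)CO[Si](c1ccccc1)(c1ccccc1)C(C)(C)C | intermediate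
12 | dilithium dienediolate (dianion) of 11 | C/C(=C/CC1=C(O[Li])CCC=C1O[Li])CO[Si](c1ccccc1)(c1ccccc1)C(C)(C)C | intermediate
13 | 4-acetyl-2-[(Z)-4-(TBDPS-oxy)-3-methylbut-2-enyl]cyclohexane-1,3-dione, bis-enol tautomer | C/C(=C/CC1=C(O)CCC(C(C)=O)=C1O)CO[Si](c1ccccc1)(c1ccccc1)C(C)(C)C | intermediate
14 | 2,4-bis(TMS-oxy)-1-[1-(TMS-oxy)vinyl]-3-[(Z)-4-(TBDPS-oxy)-3-methylbut-2-enyl]cyclohexa-1,3-diene | C/C(=C/CC1=C(O[Si](C)(C)C)CCC(C(=C)O[Si](C)(C)C)=C1O[Si](C)(C)C)CO[Si](c1ccccc1)(c1ccccc1)C(C)(C)C | intermediate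
15 | 3,4-dihydroxybenzaldehyde | O=Cc1ccc(O)c(O)c1 | starting material
16 | 3,4-bis(TBS-oxy)benzaldehyde | O=Cc1ccc(O[Si](C)(C)C(C)(C)C)c(O[Si](C)(C)C(C)(C)C)c1 | intermediate
17 | (S)-aldol TMS ether (C4 ketone, C2–OTMS, C8a–OTMS, C7–OTMS) | C/C(=C/CC1=C(O[Si](C)(C)C)CCC(C(=O)C[C@H](O[Si](C)(C)C)c2ccc(O[Si](C)(C)C(C)(C)C)c(O[Si](C)(C)C(C)(C)C)c2)=C1O[Si](C)(C)C)CO[Si](c1ccccc1)(c1ccccc1)C(C)(C)C | intermediate
18 | (2S)-2-[3,4-bis(TBS-oxy)phenyl]-7-hydroxy-8-[(Z)-4-(TBDPS-oxy)-3-methylbut-2-enyl]-2,3,5,6-tetrahydro-4H-chromen-4-one | C/C(=C/CC1=C(O)CCC2=C1O[C@H](c1ccc(O[Si](C)(C)C(C)(C)C)c(O[Si](C)(C)C(C)(C)C)c1)CC2=O)CO[Si](c1ccccc1)(c1ccccc1)C(C)(C)C | intermediate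
19 | (2S)-2-[3,4-bis(TBS-oxy)phenyl]-7-hydroxy-8-[(Z)-4-(TBDPS-oxy)-3-methylbut-2-enyl]chroman-4-one | C/C(=C/Cc1c(O)ccc2c1O[C@H](c1ccc(O[Si](C)(C)C(C)(C)C)c(O[Si](C)(C)C(C)(C)C)c1)CC2=O)CO[Si](c1ccccc1)(c1ccccc1)C(C)(C)C | intermediate
20 | (2S)-2-(3,4-dihydroxyphenyl)-7-hydroxy-8-[(Z)-4-hydroxy-3-methylbut-2-enyl]chroman-4-one | C/C(=C/Cc1c(O)ccc2c1O[C@H](c1ccc(O)c(O)c1)CC2=O)CO | target

**Step count**
Total step count: 11.
Longest linear sequence: 10 (steps 1–7 and 9–11).

**Steps most likely to fail**

**Step 9.**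
- What may go wrong: poor facial selectivity with the electron-rich aldehyde and the bulky triene. Alternatively, acid-induced ionisation or dehydration at the benzylic C2 before ring closure, followed by unselective reclosure, would erode the enantiomeric purity.
- Fallback: C2 is set first and the C2–C3 bond is brought in ready-made. The fallback sets out from 16 and 11.
- Roskamp homologation of 16 (ethyl diazoacetate, NbCl5, CH2Cl2) should give ethyl 3-[3,4-bis(TBS-oxy)phenyl]-3-oxopropanoate F1.
- Noyori asymmetric hydrogenation (RuCl2[(R)-BINAP], H2, EtOH) should give ethyl (S)-3-[3,4-bis(TBS-oxy)phenyl]-3-hydroxypropanoate F2.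
- TESCl/imidazole should give its TES ether F3.
- Claisen-type acylation of dianion 12 (made from 11 as in step 6, with excess base) by F3 should give the delta-silyloxy triketone F4.
- TFA in CH2Cl2 at 0 °C closes F4 to 18, where the route is rejoined.

**Step 6.**
- What may go wrong: incomplete second deprotonation of the poorly soluble enolate, O-acylation, proton transfer from the acidic product, or air oxidation of the dihydroaromatic triketone.
- Fallback: one carbonyl is masked and a kinetic monoenolate is used in place of the dianion. The fallback sets out from 11.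
- TIPSOTf/Et3N should give the 3-(TIPS-oxy)cyclohex-2-enone F5.
- LDA at -78 °C (alpha-prime deprotonation next to the free carbonyl) and acetaldehyde should give the aldol F6 as a diastereomer mixture.
- Dess–Martin oxidation should give the 6-acetyl enone F7.
- AcOH/THF/H2O cleaves the labile vinylogous silyl ester to 13, where the route is rejoined.

**Step 10.**
- What may go wrong: over-oxidation once the free C7 phenol has formed (oxidative cyclisation onto the allylic side chain, or dehydrogenation of C2–C3 toward the flavone), or a sluggish reaction of the keto tautomer.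
- Fallback: the C7 oxygen is capped before oxidation, so that ring A is locked as a silyl dienol ether and no free phenol meets the oxidant. The fallback sets out from 18.
- TBSCl/imidazole should give the 7-O-TBS dihydroflavanone F8.
- DDQ with 2,6-lutidine in CH2Cl2 at 0 °C (aromatisation of a silyloxycyclohexadiene to an aryl silyl ether) should give the fully silylated flavanone F9.
- The buffered fluoride conditions of step 11 convert F9 directly into 20, where the route is rejoined.

**Further compounds**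
F1 | step 9 | ethyl 3-[3,4-bis(TBS-oxy)phenyl]-3-oxopropanoate | CCOC(=O)CC(=O)c1ccc(O[Si](C)(C)C(C)(C)C)c(O[Si](C)(C)C(C)(C)C)c1
F2 | step 9 | ethyl (S)-3-[3,4-bis(TBS-oxy)phenyl]-3-hydroxypropanoate | CCOC(=O)C[C@H](O)c1ccc(O[Si](C)(C)C(C)(C)C)c(O[Si](C)(C)C(C)(C)C)c1
F3 | step 9 | ethyl (S)-3-[3,4-bis(TBS-oxy)phenyl]-3-(TES-oxy)propanoate | CCOC(=O)C[C@H](O[Si](CC)(CC)CC)c1ccc(O[Si](C)(C)C(C)(C)C)c(O[Si](C)(C)C(C)(C)C)c1
F4 | step 9 | delta-(TES-oxy) triketone, bis-enol tautomer, (S) at the carbinol carbon | C/C(=C/CC1=C(O)CCC(C(=O)C[C@H](O[Si](CC)(CC)CC)c2ccc(O[Si](C)(C)C(C)(C)C)c(O[Si](C)(C)C(C)(C)C)c2)=C1O)CO[Si](c1ccccc1)(c1ccccc1)C(C)(C)C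
F5 | step 6 | 2-[(Z)-4-(TBDPS-oxy)-3-methylbut-2-enyl]-3-(TIPS-oxy)cyclohex-2-enone | C/C(=C/CC1=C(O[Si](C(C)C)(C(C)C)C(C)C)CCCC1=O)CO[Si](c1ccccc1)(c1ccccc1)C(C)(C)C
F6 | step 6 | 6-(1-hydroxyethyl) derivative of F5, diastereomer mixture | C/C(=C/CC1=C(O[Si](C(C)C)(C(C)C)C(C)C)CCC(C(C)O)C1=O)CO[Si](c1ccccc1)(c1ccccc1)C(C)(C)C
F7 | step 6 | 6-acetyl derivative of F5 | C/C(=C/CC1=C(O[Si](C(C)C)(C(C)C)C(C)C)CCC(C(C)=O)C1=O)CO[Si](c1ccccc1)(c1ccccc1)C(C)(C)C
F8 | step 10 | (2S)-7-O-TBS ether of 18 | C/C(=C/CC1=C(O[Si](C)(C)C(C)(C)C)CCC2=C1O[C@H](c1ccc(O[Si](C)(C)C(C)(C)C)c(O[Si](C)(C)C(C)(C)C)c1)CC2=O)CO[Si](c1ccccc1)(c1ccccc1)C(C)(C)C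
F9 | step 10 | (2S)-7-O-TBS ether of 19 | C/C(=C/Cc1c(O[Si](C)(C)C(C)(C)C)ccc2c1O[C@H](c1ccc(O[Si](C)(C)C(C)(C)C)c(O[Si](C)(C)C(C)(C)C)c1)CC2=O)CO[Si](c1ccccc1)(c1ccccc1)C(C)(C)C
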